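Remark: ring A is the benzoic acid ring (carboxyl on C1, ester oxygen on C4), ring B the central galloyl ring and ring C the terminal galloyl ring; 3,4,5-tris(benzyloxy)benzoic acid is taken as a purchased compound (otherwise two steps from gallic acid: BnBr/K2CO3, then KOH).

**Retrosynthetic overview**
- The target is reached by hydrogenolysis of five benzyl ethers and one diphenylmethylene ketal; the ring A carboxyl comes from a silyloxymethyl group by desilylation and two oxidations.
- The ring A C4–O–C(=O)–ring B ester is cut back to a diaryl ketone joining ring A C4 to the ring B carbonyl carbon (Baeyer–Villiger oxygen insertion). The strategy rests on ring A C4 sitting between the oxygens on C3 and C5, which makes ring A the migrating group.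
- The ketone comes from the ring A aryllithium (bromine on C4) and a ring B aldehyde, then oxidation. The ring C ester is put on the ring B phenol only after the organolithium step (allyl ether as temporary protection, then Steglich esterification).
- No carbocycle is built: rings A, B and C are purchased benzene rings. The only ring closed is the protecting 1,3-dioxole on ring B (step 4), which is opened again in step 14.

Key step: step 10

**Route**

Step 1
Reactants: 1 4-bromo-3,5-dihydroxybenzoic acid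
Product: 2 benzyl 3,5-bis(benzyloxy)-4-bromobenzoate
Conditions: BnBr, K2CO3, DMF, 60 °C
Reagents that add atoms: benzyl bromide, BrCc1ccccc1
Why: Williamson etherification of both phenols and O-alkylation of the carboxylate under carbonate base should proceed in one operation, the flanking bromine not blocking O-alkylation.

Step 2
Reactants: 2 benzyl 3,5-bis(benzyloxy)-4-bromobenzoate
Product: 3 [3,5-bis(benzyloxy)-4-bromophenyl]methanol
Conditions: i-Bu2AlH (DIBAL-H), CH2Cl2, −78 → 0 °C; aq. KNaC4H4O6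
Reagents that add atoms: none
Why: Hydride reduction of the benzyl ester with DIBAL-H gives the primary benzylic alcohol and leaves the aryl bromide and the benzyl ethers untouched.

Step 3
Reactants: 3 [3,5-bis(benzyloxy)-4-bromophenyl]methanol
Product: 4 {[3,5-bis(benzyloxy)-4-bromophenyl]methoxy}(tert-butyl)dimethylsilane
Conditions: TBSCl, imidazole, DMF, rt
Reagents that add atoms: tert-butyldimethylsilyl chloride, CC(C)(C)[Si](C)(C)Cl
Why: Standard imidazole-promoted silylation of a primary alcohol masks the future carboxyl carbon as a non-withdrawing group that tolerates organolithium and peracid.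

Step 4
Reactants: 5 3,4,5-trihydroxybenzaldehyde; 6 dichlorodiphenylmethane
Product: 7 7-hydroxy-2,2-diphenyl-1,3-benzodioxole-5-carbaldehyde
Conditions: K2CO3, MeCN, rt, Ar
Reagents that add atoms: none
Why: Double O-alkylation of two neighbouring phenols by the gem-dichloride closes the five-membered diphenylmethylene ketal, and because the triol is symmetric either adjacent pair gives the same product with one phenol left free.

Step 5
Reactants: 7 7-hydroxy-2,2-diphenyl-1,3-benzodioxole-5-carbaldehyde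
Product: 8 7-(allyloxy)-2,2-diphenyl-1,3-benzodioxole-5-carbaldehyde
Conditions: allyl bromide, K2CO3, DMF, rt
Reagents that add atoms: allyl bromide, C=CCBr
Why: Williamson allylation protects the remaining phenol with a group that is inert to aryllithium and is removable later without touching benzyl, silyl or ketal groups.

Step 6
Reactants: 4 {[3,5-bis(benzyloxy)-4-bromophenyl]methoxy}(tert-butyl)dimethylsilane; 8 7-(allyloxy)-2,2-diphenyl-1,3-benzodioxole-5-carbaldehyde
Product: 10 rac-[7-(allyloxy)-2,2-diphenyl-1,3-benzodioxol-5-yl]{2,6-bis(benzyloxy)-4-[(tert-butyldimethylsilyloxy)methyl]phenyl}methanol, via ring A aryllithium 9 (not isolated)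
Conditions: n-BuLi, THF, −78 °C; then 8, −78 °C; aq. NH4Cl
Reagents that add atoms: n-butyllithium, CCCC[Li] (its lithium is carried only in intermediate 9)
Why: Bromine–lithium exchange at −78 °C is faster than any attack on the ethers, and the aryllithium, held by its two ortho oxygens, undergoes 1,2-addition to the non-enolisable aldehyde; the new carbinol centre forms racemic and is erased by the next oxidation.

Step 7
Reactants: 10 rac-[7-(allyloxy)-2,2-diphenyl-1,3-benzodioxol-5-yl]{2,6-bis(benzyloxy)-4-[(tert-butyldimethylsilyloxy)methyl]phenyl}methanol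
Product: 11 [7-(allyloxy)-2,2-diphenyl-1,3-benzodioxol-5-yl]{2,6-bis(benzyloxy)-4-[(tert-butyldimethylsilyloxy)methyl]phenyl}methanone
Conditions: Dess–Martin periodinane, NaHCO3, CH2Cl2, rt
Reagents that add atoms: none
Why: Dess–Martin oxidation of a doubly benzylic secondary alcohol to the diaryl ketone is reliable even at a crowded carbinol, and the buffer protects the silyl ether and the ketal.

Step 8
Reactants: 11 [7-(allyloxy)-2,2-diphenyl-1,3-benzodioxol-5-yl]{2,6-bis(benzyloxy)-4-[(tert-butyldimethylsilyloxy)methyl]phenyl}methanone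
Product: 12 {2,6-bis(benzyloxy)-4-[(tert-butyldimethylsilyloxy)methyl]phenyl}(7-hydroxy-2,2-diphenyl-1,3-benzodioxol-5-yl)methanone
Conditions: Pd(PPh3)4 (cat.), morpholine, THF, rt
Reagents that add atoms: none
Why: Palladium-catalysed allyl transfer to morpholine (Tsuji–Trost deallylation) frees the ring B phenol selectively, since benzyl ethers, the silyl ether, the ketal and the hindered ketone do not react.

Step 9
Reactants: 12 {2,6-bis(benzyloxy)-4-[(tert-butyldimethylsilyloxy)methyl]phenyl}(7-hydroxy-2,2-diphenyl-1,3-benzodioxol-5-yl)methanone; 13 3,4,5-tris(benzyloxy)benzoic acid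
Product: 14 6-{2,6-bis(benzyloxy)-4-[(tert-butyldimethylsilyloxy)methyl]benzoyl}-2,2-diphenyl-1,3-benzodioxol-4-yl 3,4,5-tris(benzyloxy)benzoate
Conditions: EDC·HCl, DMAP, CH2Cl2, rt
Reagents that add atoms: none
Why: Steglich esterification through the N-acylpyridinium species acylates the phenol, which has only one ortho substituent, and installs the ring C ester that also deactivates ring B for the next step.

Step 10
Reactants: 14 6-{2,6-bis(benzyloxy)-4-[(tert-butyldimethylsilyloxy)methyl]benzoyl}-2,2-diphenyl-1,3-benzodioxol-4-yl 3,4,5-tris(benzyloxy)benzoate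
Product: 16 2,6-bis(benzyloxy)-4-[(tert-butyldimethylsilyloxy)methyl]phenyl 7-{[3,4,5-tris(benzyloxy)benzoyl]oxy}-2,2-diphenyl-1,3-benzodioxole-5-carboxylate, via Criegee adduct 15 (not isolated)
Conditions: mCPBA, NaHCO3, CH2Cl2, 0 °C → rt, dark
Reagents that add atoms: mCPBA (3-chloroperbenzoic acid), O=C(OO)c1cccc(Cl)c1
Why: The peracid adds to the ketone carbonyl, which is twisted out of conjugation with ring A and therefore electrophilic, to give Criegee adduct 15, and an aryl group then shifts from carbon to the proximal peroxide oxygen as 3-chlorobenzoate leaves. This is the Baeyer–Villiger oxidation of an electron-rich benzophenone to an aryl benzoate, a known reaction type; no ring is closed and no stereocentre is formed. The step needs ring A and not ring B to migrate: the benzyloxy groups on C3 and C5 of ring A stabilise the positive charge building at the migrating C4, the para silyloxymethyl group is not electron-withdrawing, and migration relieves crowding at the doubly ortho-substituted carbon. Ring B offers only one para oxygen and carries a meta acyloxy group that lowers its migratory aptitude. The bicarbonate buffer keeps the silyl ether and the ketal away from acid, and the ester, ether and ketal groups are inert to the peracid.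

Step 11
Reactants: 16 2,6-bis(benzyloxy)-4-[(tert-butyldimethylsilyloxy)methyl]phenyl 7-{[3,4,5-tris(benzyloxy)benzoyl]oxy}-2,2-diphenyl-1,3-benzodioxole-5-carboxylate
Product: 17 2,6-bis(benzyloxy)-4-(hydroxymethyl)phenyl 7-{[3,4,5-tris(benzyloxy)benzoyl]oxy}-2,2-diphenyl-1,3-benzodioxole-5-carboxylate
Conditions: HF·pyridine, pyridine, THF, 0 °C → rt
Reagents that add atoms: none
Why: Fluoride-driven desilylation under weakly acidic, non-nucleophilic conditions should free the primary alcohol without cleaving the two aryl esters, which basic fluoride sources would endanger.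

Step 12
Reactants: 17 2,6-bis(benzyloxy)-4-(hydroxymethyl)phenyl 7-{[3,4,5-tris(benzyloxy)benzoyl]oxy}-2,2-diphenyl-1,3-benzodioxole-5-carboxylate
Product: 18 2,6-bis(benzyloxy)-4-formylphenyl 7-{[3,4,5-tris(benzyloxy)benzoyl]oxy}-2,2-diphenyl-1,3-benzodioxole-5-carboxylate
Conditions: Dess–Martin periodinane, NaHCO3, CH2Cl2, rt
Reagents that add atoms: none
Why: Dess–Martin oxidation of the benzylic alcohol stops cleanly at the aldehyde under neutral conditions that spare the esters and the ketal.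

Step 13
Reactants: 18 2,6-bis(benzyloxy)-4-formylphenyl 7-{[3,4,5-tris(benzyloxy)benzoyl]oxy}-2,2-diphenyl-1,3-benzodioxole-5-carboxylate
Product: 19 3,5-bis(benzyloxy)-4-[(7-{[3,4,5-tris(benzyloxy)benzoyl]oxy}-2,2-diphenyl-1,3-benzodioxole-5-carbonyl)oxy]benzoic acid
Conditions: NaClO2, NaH2PO4, 2-methyl-2-butene, t-BuOH/THF/H2O, 0 °C → rt
Reagents that add atoms: sodium chlorite, [Na+].[O-]Cl=O
Why: Pinnick oxidation converts the aryl aldehyde to the acid at mildly acidic pH, and the alkene scavenger removes hypochlorous acid before it can chlorinate the electron-rich rings.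

Step 14
Reactants: 19 3,5-bis(benzyloxy)-4-[(7-{[3,4,5-tris(benzyloxy)benzoyl]oxy}-2,2-diphenyl-1,3-benzodioxole-5-carbonyl)oxy]benzoic acid
Product: 20 3,5-dihydroxy-4-({3,4-dihydroxy-5-[(3,4,5-trihydroxybenzoyl)oxy]benzoyl}oxy)benzoic acid (CNP0202676.0)
Conditions: H2 (1 atm), Pd/C, THF, rt; filtration and evaporation without base or alcohol
Reagents that add atoms: none
Why: Catalytic hydrogenolysis cleaves the five benzyl ethers and the doubly benzylic diphenylmethylene ketal in one operation, and the neutral aprotic medium should avoid solvolysis or migration of the two depside esters.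

**Compound list**
1 | 4-bromo-3,5-dihydroxybenzoic acid | O=C(O)c1cc(O)c(Br)c(O)c1 | starting material
2 | benzyl 3,5-bis(benzyloxy)-4-bromobenzoate | O=C(OCc1ccccc1)c1cc(OCc2ccccc2)c(Br)c(OCc2ccccc2)c1 | intermediate
3 | [3,5-bis(benzyloxy)-4-bromophenyl]methanol | OCc1cc(OCc2ccccc2)c(Br)c(OCc2ccccc2)c1 | intermediate
4 | {[3,5-bis(benzyloxy)-4-bromophenyl]methoxy}(tert-butyl)dimethylsilane | CC(C)(C)[Si](C)(C)OCc1cc(OCc2ccccc2)c(Br)c(OCc2ccccc2)c1 | intermediate
5 | 3,4,5-trihydroxybenzaldehyde | O=Cc1cc(O)c(O)c(O)c1 | starting material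
6 | dichlorodiphenylmethane | ClC(Cl)(c1ccccc1)c1ccccc1 | starting material
7 | 7-hydroxy-2,2-diphenyl-1,3-benzodioxole-5-carbaldehyde | O=Cc1cc(O)c2OC(c3ccccc3)(c3ccccc3)Oc2c1 | intermediate
8 | 7-(allyloxy)-2,2-diphenyl-1,3-benzodioxole-5-carbaldehyde | O=Cc1cc(OCC=C)c2OC(c3ccccc3)(c3ccccc3)Oc2c1 | intermediate
9 | {2,6-bis(benzyloxy)-4-[(tert-butyldimethylsilyloxy)methyl]phenyl}lithium (not isolated) | CC(C)(C)[Si](C)(C)OCc1cc(OCc2ccccc2)c([Li])c(OCc2ccccc2)c1 | intermediate
10 | rac-[7-(allyloxy)-2,2-diphenyl-1,3-benzodioxol-5-yl]{2,6-bis(benzyloxy)-4-[(tert-butyldimethylsilyloxy)methyl]phenyl}methanol | CC(C)(C)[Si](C)(C)OCc1cc(OCc2ccccc2)c(C(O)c2cc(OCC=C)c3OC(c4ccccc4)(c4ccccc4)Oc3c2)c(OCc2ccccc2)c1 | intermediate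
11 | [7-(allyloxy)-2,2-diphenyl-1,3-benzodioxol-5-yl]{2,6-bis(benzyloxy)-4-[(tert-butyldimethylsilyloxy)methyl]phenyl}methanone | CC(C)(C)[Si](C)(C)OCc1cc(OCc2ccccc2)c(C(=O)c2cc(OCC=C)c3OC(c4ccccc4)(c4ccccc4)Oc3c2)c(OCc2ccccc2)c1 | intermediate
12 | {2,6-bis(benzyloxy)-4-[(tert-butyldimethylsilyloxy)methyl]phenyl}(7-hydroxy-2,2-diphenyl-1,3-benzodioxol-5-yl)methanone | CC(C)(C)[Si](C)(C)OCc1cc(OCc2ccccc2)c(C(=O)c2cc(O)c3OC(c4ccccc4)(c4ccccc4)Oc3c2)c(OCc2ccccc2)c1 | intermediate
13 | 3,4,5-tris(benzyloxy)benzoic acid | O=C(O)c1cc(OCc2ccccc2)c(OCc2ccccc2)c(OCc2ccccc2)c1 | starting material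
14 | 6-{2,6-bis(benzyloxy)-4-[(tert-butyldimethylsilyloxy)methyl]benzoyl}-2,2-diphenyl-1,3-benzodioxol-4-yl 3,4,5-tris(benzyloxy)benzoate | CC(C)(C)[Si](C)(C)OCc1cc(OCc2ccccc2)c(C(=O)c2cc(OC(=O)c3cc(OCc4ccccc4)c(OCc4ccccc4)c(OCc4ccccc4)c3)c3OC(c4ccccc4)(c4ccccc4)Oc3c2)c(OCc2ccccc2)c1 | intermediate
15 | Criegee adduct of 14 with 3-chloroperbenzoic acid (not isolated) | CC(C)(C)[Si](C)(C)OCc1cc(OCc2ccccc2)c(C(O)(OOC(=O)c2cccc(Cl)c2)c2cc(OC(=O)c3cc(OCc4ccccc4)c(OCc4ccccc4)c(OCc4ccccc4)c3)c3OC(c4ccccc4)(c4ccccc4)Oc3c2)c(OCc2ccccc2)c1 | intermediate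
16 | 2,6-bis(benzyloxy)-4-[(tert-butyldimethylsilyloxy)methyl]phenyl 7-{[3,4,5-tris(benzyloxy)benzoyl]oxy}-2,2-diphenyl-1,3-benzodioxole-5-carboxylate | CC(C)(C)[Si](C)(C)OCc1cc(OCc2ccccc2)c(OC(=O)c2cc(OC(=O)c3cc(OCc4ccccc4)c(OCc4ccccc4)c(OCc4ccccc4)c3)c3OC(c4ccccc4)(c4ccccc4)Oc3c2)c(OCc2ccccc2)c1 | intermediate
17 | 2,6-bis(benzyloxy)-4-(hydroxymethyl)phenyl 7-{[3,4,5-tris(benzyloxy)benzoyl]oxy}-2,2-diphenyl-1,3-benzodioxole-5-carboxylate | OCc1cc(OCc2ccccc2)c(OC(=O)c2cc(OC(=O)c3cc(OCc4ccccc4)c(OCc4ccccc4)c(OCc4ccccc4)c3)c3OC(c4ccccc4)(c4ccccc4)Oc3c2)c(OCc2ccccc2)c1 | intermediate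
18 | 2,6-bis(benzyloxy)-4-formylphenyl 7-{[3,4,5-tris(benzyloxy)benzoyl]oxy}-2,2-diphenyl-1,3-benzodioxole-5-carboxylate | O=Cc1cc(OCc2ccccc2)c(OC(=O)c2cc(OC(=O)c3cc(OCc4ccccc4)c(OCc4ccccc4)c(OCc4ccccc4)c3)c3OC(c4ccccc4)(c4ccccc4)Oc3c2)c(OCc2ccccc2)c1 | intermediate
19 | 3,5-bis(benzyloxy)-4-[(7-{[3,4,5-tris(benzyloxy)benzoyl]oxy}-2,2-diphenyl-1,3-benzodioxole-5-carbonyl)oxy]benzoic acid | O=C(O)c1cc(OCc2ccccc2)c(OC(=O)c2cc(OC(=O)c3cc(OCc4ccccc4)c(OCc4ccccc4)c(OCc4ccccc4)c3)c3OC(c4ccccc4)(c4ccccc4)Oc3c2)c(OCc2ccccc2)c1 | intermediate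
20 | 3,5-dihydroxy-4-({3,4-dihydroxy-5-[(3,4,5-trihydroxybenzoyl)oxy]benzoyl}oxy)benzoic acid (CNP0202676.0) | O=C(O)c1cc(O)c(OC(=O)c2cc(O)c(O)c(OC(=O)c3cc(O)c(O)c(O)c3)c2)c(O)c1 | target

**Step count and risks**

Total step count: 14. Longest linear sequence: 12 steps (steps 1–3 and 6–14, from compound 1).

Steps most likely to fail:

1. Step 10. The peracid may add too slowly to the crowded carbonyl, ring B may migrate in competition with ring A, or the electron-rich ring A may be hydroxylated by the peracid. The fallback builds the same ester by acylating a ring A phenol; it sets out from bromide 4 (with aldehyde 7 and acid 13) and comes back to the route at 16. Aryllithium 9 (n-BuLi, THF, −78 °C) is trapped with B(OMe)3 to give dimethyl {2,6-bis(benzyloxy)-4-[(tert-butyldimethylsilyloxy)methyl]phenyl}boronate F1 (not isolated), which NaOH/H2O2 oxidises to 2,6-bis(benzyloxy)-4-[(tert-butyldimethylsilyloxy)methyl]phenol F2. Aldehyde 7 is esterified with acid 13 (EDC·HCl, DMAP, CH2Cl2) to 6-formyl-2,2-diphenyl-1,3-benzodioxol-4-yl 3,4,5-tris(benzyloxy)benzoate F3. Pinnick oxidation (NaClO2, NaH2PO4, 2-methyl-2-butene) then gives 7-{[3,4,5-tris(benzyloxy)benzoyl]oxy}-2,2-diphenyl-1,3-benzodioxole-5-carboxylic acid F4. Steglich coupling of F4 with the hindered phenol F2 (EDC·HCl, DMAP, CH2Cl2, prolonged) should then give 16.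

2. Step 6. The doubly ortho-substituted aryllithium may add slowly to the aldehyde, leaving time for proton transfer from its own benzylic OCH2 groups, Wittig rearrangement or simple protonation. The fallback reverses the polarity of the two fragments; it sets out from bromide 4 and comes back at 10. Aryllithium 9 is trapped at −78 °C with the small electrophile DMF to give 2,6-bis(benzyloxy)-4-[(tert-butyldimethylsilyloxy)methyl]benzaldehyde F5. Purchased 5-bromobenzene-1,2,3-triol F6 is ketalised with 6 (K2CO3, MeCN) to 6-bromo-2,2-diphenyl-1,3-benzodioxol-4-ol F7 and allylated (allyl bromide, K2CO3, DMF) to 4-(allyloxy)-6-bromo-2,2-diphenyl-1,3-benzodioxole F8. Bromine–lithium exchange (n-BuLi, THF, −78 °C) gives the unhindered, benzyl-free [7-(allyloxy)-2,2-diphenyl-1,3-benzodioxol-5-yl]lithium F9 (not isolated), which should add to aldehyde F5 to give 10.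

3. Step 14. Hydrogenolysis of the ketal may stall after the benzyl ethers have gone, and during a long reaction the galloyl groups may migrate between neighbouring free phenols or the depside esters may be cleaved. The fallback removes the groups by acid and Lewis acid instead; it sets out from 19 and comes back at 20. Aqueous trifluoroacetic acid in CH2Cl2 hydrolyses the ketal to 3,5-bis(benzyloxy)-4-[(3,4-dihydroxy-5-{[3,4,5-tris(benzyloxy)benzoyl]oxy}benzoyl)oxy]benzoic acid F10. BCl3 with pentamethylbenzene in CH2Cl2 at −78 °C then transfers the five benzyl groups to the scavenger under acidic conditions, in which acyl migration is slow, to give 20.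

**Further compounds**
F1 | step 10 | dimethyl {2,6-bis(benzyloxy)-4-[(tert-butyldimethylsilyloxy)methyl]phenyl}boronate (not isolated) | CC(C)(C)[Si](C)(C)OCc1cc(OCc2ccccc2)c(B(OC)OC)c(OCc2ccccc2)c1
F2 | step 10 | 2,6-bis(benzyloxy)-4-[(tert-butyldimethylsilyloxy)methyl]phenol | CC(C)(C)[Si](C)(C)OCc1cc(OCc2ccccc2)c(O)c(OCc2ccccc2)c1
F3 | step 10 | 6-formyl-2,2-diphenyl-1,3-benzodioxol-4-yl 3,4,5-tris(benzyloxy)benzoate | O=Cc1cc(OC(=O)c2cc(OCc3ccccc3)c(OCc3ccccc3)c(OCc3ccccc3)c2)c2OC(c3ccccc3)(c3ccccc3)Oc2c1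
F4 | step 10 | 7-{[3,4,5-tris(benzyloxy)benzoyl]oxy}-2,2-diphenyl-1,3-benzodioxole-5-carboxylic acid | O=C(O)c1cc(OC(=O)c2cc(OCc3ccccc3)c(OCc3ccccc3)c(OCc3ccccc3)c2)c2OC(c3ccccc3)(c3ccccc3)Oc2c1
F5 | step 6 | 2,6-bis(benzyloxy)-4-[(tert-butyldimethylsilyloxy)methyl]benzaldehyde | CC(C)(C)[Si](C)(C)OCc1cc(OCc2ccccc2)c(C=O)c(OCc2ccccc2)c1
F6 | step 6 | 5-bromobenzene-1,2,3-triol (purchased) | Oc1cc(Br)cc(O)c1O
F7 | step 6 | 6-bromo-2,2-diphenyl-1,3-benzodioxol-4-ol | Oc1cc(Br)cc2OC(c3ccccc3)(c3ccccc3)Oc12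
F8 | step 6 | 4-(allyloxy)-6-bromo-2,2-diphenyl-1,3-benzodioxole | C=CCOc1cc(Br)cc2OC(c3ccccc3)(c3ccccc3)Oc12
F9 | step 6 | [7-(allyloxy)-2,2-diphenyl-1,3-benzodioxol-5-yl]lithium (not isolated) | C=CCOc1cc([Li])cc2OC(c3ccccc3)(c3ccccc3)Oc12
F10 | step 14 | 3,5-bis(benzyloxy)-4-[(3,4-dihydroxy-5-{[3,4,5-tris(benzyloxy)benzoyl]oxy}benzoyl)oxy]benzoic acid | O=C(O)c1cc(OCc2ccccc2)c(OC(=O)c2cc(O)c(O)c(OC(=O)c3cc(OCc4ccccc4)c(OCc4ccccc4)c(OCc4ccccc4)c3)c2)c(OCc2ccccc2)c1
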